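Its constants are assumed; the flask was simulated.

A charge of solid base, fed slowly into solution, takes up the acid set free by the coupling.

electrophile 10 mM; nucleophile 9.50 mM; solid base 10.0 mM; time 6.0 d

    electrophile + nucleophile → acid set free + target (k1 = 4.9 L mol⁻¹ h⁻¹)
    nucleophile + acid set free ⇌ protonated nucleophile, settled at all times (K2 = 3.6 × 10⁵ L mol⁻¹)
    acid set free + free base ⇌ salt of the base, settled at all times (K3 = 2.5 × 10⁶ L mol⁻¹)
    nucleophile ⇌ dormant form (K4 = 0.39, k4 = 0.027 h⁻¹)
    crystals ⇌ target, rate k5*(cs5 - [target]) while solid is left; crystals form when [target] > cs5 (cs5 = 0.46 mM, k5 = 0.42 h⁻¹)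
    solid base ⇌ free base, rate k6*(cs6 - [free base]) while solid is left; crystals form when [free base] > cs6 (cs6 = 3.6 mM, k6 = 0.032 h⁻¹)

* part of the electrophile that has reacted at 6.0 d
* share of free nucleophile in free nucleophile and protonated nucleophile together, at 6.0 d

First turn the constants into times at the charged amounts, and hold them against the run of 6.0 d.

| Process | Time |
|---|---|
| electrophile halves by step 1 | 0.62 d |
| nucleophile and dormant form settle | 0.300 d |
| solid base dissolves at full speed | 3.62 d |

Nucleophile and dormant form settle well within the run, so set dormant form = K4·N, where N is free nucleophile. Coupling starts at 0.466 mM h⁻¹, faster than base can arrive at 0.115 mM h⁻¹, so the nucleophile must hold part of the acid.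

Now divide step 2 by step 3. With H for protonated nucleophile, S for salt and F for free base, H/N = g·S/F, where g = K2/K3 is the exchange ratio, the nucleophile's hold on acid over the base's. It comes to 0.144.

Guess a free share N/(N+H) of 0.7. Step 1 then runs with an effective constant of 2.69 L mol⁻¹ h⁻¹. Treat both charges as equal at their mean, 9.75 mM; second-order decay then gives 7.71 mM reacted, or 77.1%.

The nucleophile left then holds 0.421 mM as H, so S = 7.29 mM. If the base has dissolved completely, F = 2.71 mM, and g returns a share of 72.1%.

That "if" is the weak link, so reforge it. Dissolving slows as F climbs, so take F at its mean, half the final value: the run then delivers 10.3 mM, barely above the charge. Commit to these figures.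

The forecast gives 77% and 71%, on the grounds that “acid first ties up nucleophile as its protonated form, then the base gradually frees it”. My share stands slightly higher.

The flask gives 76.3% and 72.6%, both within the forecast's margins. At 6.00 d the flask's solid base stands at 0%, and 7.24 mM of salt against 2.76 mM of free base puts the nucleophile's hold on acid, through g, at 0.378 of the free form. The neighbour flask with 4.0 mM of solid base has 3.95 mM of salt against 0.0505 mM of free base, so g gives a free share of 8.15%, and 65.6% of its electrophile has reacted.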